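The daucane core is cut across the seven-membered ring (C1, C5–C10) at C7–C8 and C1–C10. That ring shows a C8=C9 alkene flanked by the C7 methylene and by oxygenated C10, which adjoins quaternary C1, while C6 carries oxygen: the pattern left by a cis-divinylcyclopropane Cope rearrangement. One operation, rhodium-carbenoid cyclopropanation of a terpinen-4-ol-derived 2-silyloxydiene by an (E)-4-acetoxy vinyldiazoacetate followed by sigmatropic ring expansion, closes this ring, creates C1 and C10, and delivers C6, C8 and C10 with the right functional handles. The precursor is a cyclopentene carrying the silyl-protected C4 carbinol, the C1 methyl group and a 1-silyloxyvinyl group at C5.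

Key step: step 9

Remarks on the chemistry (valid for all steps)
- Numbering: C1 methyl-bearing fusion carbon; C2, C3 ring CH2; C4 carbinol carbon with isopropyl; C5 fusion CH; C6 veratrate carbon; C7 CH2; C8=C9 alkene with methyl on C8; C10 angelate carbon. α is the face of the C1 methyl group, β the other face. The target has 4-OH α, isopropyl β, H5 β, O6 β, O10 β, i.e. (1S,4R,5S,6S,10R).
- Assumption: commercial (S)-(+)-terpinen-4-ol of high enantiomeric purity is used; its purity limits that of the target.
- The carbinol carbon is never touched. Its descriptor changes from S to R from compound 6 onward (diene 9 is therefore R), only because the ring alkenyl carbon outranks isopropyl.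
- Three design choices: the carbinol is silylated before ozonolysis, so no free β-hydroxy aldehyde or hemiketal is formed. Both hydride steps precede both acylations, so no angelate or veratrate is exposed to hydride. The C4 hydroxyl is freed before the C6 reduction, so it can direct the hydride.
- The catalyst enantiomer is fixed as Rh2(S-DOSP)4 (DOSP = 1-(4-dodecylbenzenesulfonyl)prolinate). This rests on the reported sense of induction of this catalyst family with styrene-type alkenes, recalled and not re-derived here, so the antipodal catalyst is the first control experiment.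

Step 1
Reactants: 1 (S)-terpinen-4-ol
Product: 2 triethylsilyl ether of (S)-terpinen-4-ol
Conditions: Et3SiOTf, 2,6-lutidine, CH2Cl2, 0 °C to rt
Reagents that add atoms: triethylsilyl trifluoromethanesulfonate, CC[Si](CC)(CC)OS(=O)(=O)C(F)(F)F
Why: Silyl ether formation with a silyl triflate and a hindered pyridine base protects the tertiary alcohol without touching the stereocentre, so that the later β-oxygenated carbonyl compounds cannot undergo retro-aldol cleavage or hemiketal formation.

Step 2
Reactants: 2 triethylsilyl ether of (S)-terpinen-4-ol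
Product: 4 (3S)-3-isopropyl-6-oxo-3-(triethylsilyloxy)heptanal, via ozonide 3 (not isolated)
Conditions: O3, CH2Cl2, −78 °C; then PPh3, −78 °C to rt
Reagents that add atoms: ozone, [O-][O+]=O
Why: Ozonolysis of the only alkene (1,3-dipolar cycloaddition, cycloreversion, recombination) and phosphine reduction of the ozonide should give the 1,6-keto aldehyde, silyl ethers being inert to ozone.

Step 3
Reactants: 4 (3S)-3-isopropyl-6-oxo-3-(triethylsilyloxy)heptanal
Product: 6 (5R)-5-isopropyl-2-methyl-5-(triethylsilyloxy)cyclopent-1-ene-1-carbaldehyde, via aldol 5 (not isolated)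
Conditions: piperidine (cat.), AcOH (cat.), toluene, 50 °C
Reagents that add atoms: none
Why: Amine-salt intramolecular aldol condensation, in which the enamine of the aldehyde attacks the methyl ketone in a five-membered closure and dehydration gives the conjugated cyclopentene carbaldehyde, the usual regiochemistry of 6-oxoheptanals under these conditions.

Step 4
Reactants: 6 (5R)-5-isopropyl-2-methyl-5-(triethylsilyloxy)cyclopent-1-ene-1-carbaldehyde
Product: 7 1-[(5R)-5-isopropyl-2-methyl-5-(triethylsilyloxy)cyclopent-1-en-1-yl]ethan-1-ol (both carbinol epimers)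
Conditions: MeMgBr, THF, −78 to 0 °C
Reagents that add atoms: methylmagnesium bromide, C[Mg]Br
Why: Grignard 1,2-addition to the β,β-disubstituted enal; the new carbinol centre is formed as a mixture that the next oxidation erases.

Step 5
Reactants: 7 1-[(5R)-5-isopropyl-2-methyl-5-(triethylsilyloxy)cyclopent-1-en-1-yl]ethan-1-ol
Product: 8 1-[(5R)-5-isopropyl-2-methyl-5-(triethylsilyloxy)cyclopent-1-en-1-yl]ethan-1-one
Conditions: (n-Pr4N)RuO4 (cat.), N-methylmorpholine N-oxide, 4 Å MS, CH2Cl2, rt
Reagents that add atoms: none
Why: Ley–Griffith oxidation of the secondary allylic alcohol to the enone under neutral conditions that leave the tertiary silyl ether intact.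

Step 6
Reactants: 8 1-[(5R)-5-isopropyl-2-methyl-5-(triethylsilyloxy)cyclopent-1-en-1-yl]ethan-1-one
Product: 9 (R)-configured 2-silyloxydiene, tert-butyl({1-[(5R)-5-isopropyl-2-methyl-5-(triethylsilyloxy)cyclopent-1-en-1-yl]ethenyl}oxy)dimethylsilane
Conditions: t-BuMe2SiOTf, Et3N, CH2Cl2, 0 °C
Reagents that add atoms: tert-butyldimethylsilyl trifluoromethanesulfonate, CC(C)(C)[Si](C)(C)OS(=O)(=O)C(F)(F)F
Why: Soft enolisation (silyl triflate and amine) removes a proton from the acetyl methyl group, the kinetically preferred site of the enone, to give the cross-conjugated silyl enol ether.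

Step 7
Reactants: 10 methyl 4-oxobutanoate
Product: 11 methyl (E)-4-acetoxybut-3-enoate
Conditions: Ac2O, KOAc, 120 °C; E isomer separated by chromatography
Reagents that add atoms: acetic anhydride, CC(=O)OC(C)=O
Why: Enol acetylation of the enolisable aldehyde (O-acylation of its enolate) should give an E/Z mixture, from which the E isomer is taken because this geometry later becomes the C10 configuration.

Step 8
Reactants: 11 methyl (E)-4-acetoxybut-3-enoate
Product: 12 methyl (E)-4-acetoxy-2-diazobut-3-enoate
Conditions: 4-acetamidobenzenesulfonyl azide, DBU, MeCN, 0 °C; used at once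
Reagents that add atoms: 4-acetamidobenzenesulfonyl azide, CC(=O)Nc1ccc(cc1)S(=O)(=O)N=[N+]=[N-]
Why: Regitz diazo transfer to the dienolate of the β,γ-unsaturated ester gives the vinyldiazoacetate with the alkene geometry retained; it is kept cold because such diazo esters can cyclise to pyrazoles.

Step 9
Reactants: 9 (R)-configured 2-silyloxydiene; 12 methyl (E)-4-acetoxy-2-diazobut-3-enoate
Product: 14 bicyclic cycloheptadiene with C5=C6 silyl enol ether (6-OSiMe2t-Bu), C8=C9 (8-CO2Me), 10β-acetoxy, 1α-methyl and 4α-OSiEt3 (1S,4R,10R), via cis-divinylcyclopropane 13 (not isolated)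
Conditions: Rh2(S-DOSP)4 (2 mol %), hexanes, −40 °C, slow addition of 12 (1.5 equiv, in toluene); then 80 °C
Reagents that add atoms: none
Why: Rh2(S-DOSP)4 releases N2 from 12, and the donor/acceptor carbenoid adds in a concerted, asynchronous [2+1] step to the electron-rich silyloxyvinyl group of 9 (C7–C8 and C6–C8); cis-divinylcyclopropane 13 then undergoes a [3,3]-sigmatropic shift through a boat transition state that breaks C6–C8 and joins C1 to C10. This is the known tandem cyclopropanation/Cope rearrangement (formal (4+3) cycloaddition) of vinyldiazoacetates with 2-silyloxydienes, here with a less usual 4-acyloxy group on the carbenoid. The seven-membered ring is closed in the sigmatropic step by bonding of the two vinyl termini, after the transient three-membered ring has been closed by carbene transfer and opened again. C1 follows from the configuration of 13 (C8 S, C6 R), which is set by the carbenoid face that the S-configured catalyst is expected to leave open; C10 follows from C1 through the boat geometry, because the E enol acetate places O10 on the side of C2 and anti to the C1 methyl group. The step needs attack at the silyloxyvinyl group (the ring alkene is tetrasubstituted and inert), a cis relation of the cyclopentenyl and acetoxyvinyl groups on the cyclopropane (the usual syn preference of the alkene π-substituent for the carbenoid donor group), and catalyst control over the weak bias of C4. Because the C1 methyl group points into the boat, the rearrangement is expected to need the final warming.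

Step 10
Reactants: 14 bicyclic cycloheptadiene (8-CO2Me, 10β-OAc)
Product: 15 ene-diol with 8-CH2OH and 10β-OH, C5=C6 silyl enol ether and 4α-OSiEt3 retained (1S,4R,10R)
Conditions: i-Bu2AlH (6 equiv), CH2Cl2, −78 to −20 °C; aq. KNaC4H4O6
Reagents that add atoms: none
Why: Aluminium hydride 1,2-reduction turns the conjugated methyl ester into the primary allylic alcohol and cleaves the acetate in the same operation, while the silyl enol ether, the silyl ether and all stereocentres are untouched.

Step 11
Reactants: 15 ene-diol (8-CH2OH, 10β-OH)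
Product: 17 allylic chloride with 8-CH2Cl and free 10β-OH, via mesylate 16 (not isolated)
Conditions: MsCl, 2,4,6-collidine, LiCl, DMF, 0 °C
Reagents that add atoms: lithium chloride, [Li+].[Cl-]
Why: Selective sulfonylation of the primary allylic alcohol followed by in situ SN2 displacement by chloride, the neopentylic C10 hydroxyl being too hindered to react.

Step 12
Reactants: 17 allylic chloride (8-CH2Cl, 10β-OH)
Product: 18 allylic alcohol with 8-methyl and 10β-OH, C5=C6 silyl enol ether and 4α-OSiEt3 (1S,4R,10R)
Conditions: LiBHEt3, THF, 0 °C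
Reagents that add atoms: none
Why: SN2 hydride displacement of the primary allylic chloride gives the C8 methyl group, attack at the more hindered C9 (SN2') being disfavoured.

Step 13
Reactants: 18 allylic alcohol (8-methyl, 10β-OH); 19 angelic acid
Product: 21 10β-angelate with C5=C6 silyl enol ether and 4α-OSiEt3 (1S,4R,10R), via mixed anhydride 20 (not isolated)
Conditions: 19, 2,4,6-Cl3C6H2COCl, Et3N, toluene, rt; then 18, 80 °C
Reagents that add atoms: none
Why: Yamaguchi esterification, in which the mixed anhydride acylates the hindered C10 alcohol at the angeloyl carbonyl with retention at C10; leaving out nucleophilic catalysts avoids isomerisation to the tiglate.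

Step 14
Reactants: 21 10β-angelate with C5=C6 silyl enol ether and 4α-OSiEt3
Product: 23 β-hydroxy ketone with 6-oxo, 4α-OH, H5 β and 10β-angelate (1S,4R,5R,10R), via silyloxy ketone 22 (not isolated)
Conditions: HF·pyridine, pyridine, THF, 0 °C to rt
Reagents that add atoms: none
Why: Protodesilylation of the silyl enol ether should place hydrogen on C5 from the β face, opposite the C1 methyl and C4 silyloxy groups, giving the trans ring fusion; this is also the epimer with C6 anti to isopropyl and able to hydrogen-bond to the C4 hydroxyl, which is freed by the slower cleavage of the tertiary silyl ether in a medium too acidic for retro-aldol cleavage.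

Step 15
Reactants: 23 β-hydroxy ketone (6-oxo, 4α-OH)
Product: 24 4α,6β-diol with 10β-angelate (1S,4R,5S,6S,10R)
Conditions: Me4NBH(OAc)3, MeCN/AcOH, −30 to 0 °C
Reagents that add atoms: none
Why: Saksena–Evans hydroxyl-directed reduction, in which the C4 hydroxyl binds boron and delivers hydride to the α face of the C6 ketone, giving the 4,6-anti diol (6S) without reducing the angelate.

Step 16
Reactants: 24 4α,6β-diol with 10β-angelate; 25 3,4-dimethoxybenzoyl chloride
Product: 26 CNP0142353.1, (1S,4R,5S,6S,10R)-10-angeloyloxy-4-hydroxy-6-veratroyloxydauc-8-ene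
Conditions: 25, pyridine, DMAP (cat.), CH2Cl2, 0 °C to rt
Reagents that add atoms: none
Why: Acylation of the secondary C6 alcohol by the acid chloride under nucleophilic catalysis, the tertiary C4 hydroxyl being too hindered to react and no stereocentre being affected.

Compound list
1 | (S)-terpinen-4-ol | CC1=CC[C@](O)(C(C)C)CC1 | starting material
2 | triethylsilyl ether of (S)-terpinen-4-ol | CC1=CC[C@](O[Si](CC)(CC)CC)(C(C)C)CC1 | intermediate
3 | ozonide (1,2,4-trioxolane) of 2, diastereomer mixture, not isolated | CC12CC[C@@](O[Si](CC)(CC)CC)(C(C)C)CC(OO1)O2 | intermediate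
4 | (3S)-3-isopropyl-6-oxo-3-(triethylsilyloxy)heptanal | CC(=O)CC[C@@](O[Si](CC)(CC)CC)(C(C)C)CC=O | intermediate
5 | (5R)-2-hydroxy-5-isopropyl-2-methyl-5-(triethylsilyloxy)cyclopentane-1-carbaldehyde, diastereomer mixture, not isolated | O=CC1C(C)(O)CC[C@@]1(O[Si](CC)(CC)CC)C(C)C | intermediate
6 | (5R)-5-isopropyl-2-methyl-5-(triethylsilyloxy)cyclopent-1-ene-1-carbaldehyde | O=CC1=C(C)CC[C@@]1(O[Si](CC)(CC)CC)C(C)C | intermediate
7 | 1-[(5R)-5-isopropyl-2-methyl-5-(triethylsilyloxy)cyclopent-1-en-1-yl]ethan-1-ol, carbinol epimers | CC(O)C1=C(C)CC[C@@]1(O[Si](CC)(CC)CC)C(C)C | intermediate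
8 | 1-[(5R)-5-isopropyl-2-methyl-5-(triethylsilyloxy)cyclopent-1-en-1-yl]ethan-1-one | CC(=O)C1=C(C)CC[C@@]1(O[Si](CC)(CC)CC)C(C)C | intermediate
9 | (R)-configured 2-silyloxydiene | C=C(O[Si](C)(C)C(C)(C)C)C1=C(C)CC[C@@]1(O[Si](CC)(CC)CC)C(C)C | intermediate
10 | methyl 4-oxobutanoate | COC(=O)CCC=O | starting material
11 | methyl (E)-4-acetoxybut-3-enoate | COC(=O)C/C=C/OC(C)=O | intermediate
12 | methyl (E)-4-acetoxy-2-diazobut-3-enoate | COC(=O)C(=[N+]=[N-])/C=C/OC(C)=O | intermediate
13 | methyl (1S,2R)-1-[(E)-2-acetoxyethenyl]-2-(tert-butyldimethylsilyloxy)-2-[(5R)-5-isopropyl-2-methyl-5-(triethylsilyloxy)cyclopent-1-en-1-yl]cyclopropane-1-carboxylate, not isolated | CC(=O)O/C=C/[C@@]1(C(=O)OC)C[C@@]1(O[Si](C)(C)C(C)(C)C)C2=C(C)CC[C@@]2(O[Si](CC)(CC)CC)C(C)C | intermediate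
14 | bicyclic cycloheptadiene: 10β-acetoxy, 8-CO2Me, C5=C6 with 6-OSiMe2t-Bu, 4α-OSiEt3 (1S,4R,10R) | CC(=O)O[C@@H]1C=C(C(=O)OC)CC(O[Si](C)(C)C(C)(C)C)=C2[C@]1(C)CC[C@@]2(O[Si](CC)(CC)CC)C(C)C | intermediate
15 | ene-diol: 8-CH2OH, 10β-OH (1S,4R,10R) | O[C@@H]1C=C(CO)CC(O[Si](C)(C)C(C)(C)C)=C2[C@]1(C)CC[C@@]2(O[Si](CC)(CC)CC)C(C)C | intermediate
16 | primary allylic mesylate of 15, not isolated | O[C@@H]1C=C(COS(C)(=O)=O)CC(O[Si](C)(C)C(C)(C)C)=C2[C@]1(C)CC[C@@]2(O[Si](CC)(CC)CC)C(C)C | intermediate
17 | allylic chloride: 8-CH2Cl, 10β-OH | O[C@@H]1C=C(CCl)CC(O[Si](C)(C)C(C)(C)C)=C2[C@]1(C)CC[C@@]2(O[Si](CC)(CC)CC)C(C)C | intermediate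
18 | allylic alcohol: 8-methyl, 10β-OH (1S,4R,10R) | O[C@@H]1C=C(C)CC(O[Si](C)(C)C(C)(C)C)=C2[C@]1(C)CC[C@@]2(O[Si](CC)(CC)CC)C(C)C | intermediate
19 | angelic acid, (Z)-2-methylbut-2-enoic acid | C/C=C(/C)C(=O)O | starting material
20 | angelic 2,4,6-trichlorobenzoic anhydride, not isolated | C/C=C(/C)C(=O)OC(=O)c1c(Cl)cc(Cl)cc1Cl | intermediate
21 | 10β-angelate with C5=C6 silyl enol ether and 4α-OSiEt3 (1S,4R,10R) | C/C=C(/C)C(=O)O[C@@H]1C=C(C)CC(O[Si](C)(C)C(C)(C)C)=C2[C@]1(C)CC[C@@]2(O[Si](CC)(CC)CC)C(C)C | intermediate
22 | 6-ketone with 4α-OSiEt3 and 10β-angelate (1S,4R,5R,10R), not isolated | C/C=C(/C)C(=O)O[C@@H]1C=C(C)CC(=O)[C@@H]2[C@]1(C)CC[C@@]2(O[Si](CC)(CC)CC)C(C)C | intermediate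
23 | β-hydroxy ketone: 6-oxo, 4α-OH, 10β-angelate (1S,4R,5R,10R) | C/C=C(/C)C(=O)O[C@@H]1C=C(C)CC(=O)[C@@H]2[C@]1(C)CC[C@@]2(O)C(C)C | intermediate
24 | 4α,6β-diol with 10β-angelate (1S,4R,5S,6S,10R) | C/C=C(/C)C(=O)O[C@@H]1C=C(C)C[C@H](O)[C@@H]2[C@]1(C)CC[C@@]2(O)C(C)C | intermediate
25 | 3,4-dimethoxybenzoyl chloride (veratroyl chloride) | COc1ccc(C(Cl)=O)cc1OC | starting material
26 | CNP0142353.1, (1S,4R,5S,6S,10R)-10-angeloyloxy-4-hydroxy-6-veratroyloxydauc-8-ene | C/C=C(/C)C(=O)O[C@@H]1C=C(C)C[C@H](OC(=O)c2ccc(OC)c(OC)c2)[C@@H]2[C@]1(C)CC[C@@]2(O)C(C)C | target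

Total step count: 16. Longest linear sequence: 14 steps (steps 1–6, 9, 10–16); steps 7 and 8 form the short branch.

Steps most likely to fail

Step 9. The carbenoid may add with the wrong facial sense, or give the trans-divinylcyclopropane. The Cope step is then slow, and configuration leaks through reversible opening of the silyloxy/ester-substituted cyclopropane bond. Cyclisation of the diazo ester to a pyrazole also competes. The fallback moves stereocontrol from the catalyst to an auxiliary on the carbenoid; it sets out from 9 and returns at 15. (S)-Pantolactone is acylated with pent-4-enoyl chloride (pyridine, CH2Cl2) to (S)-pantolactonyl pent-4-enoate F1. Ozonolysis (O3, then PPh3) through the ozonide F2 gives (S)-pantolactonyl 4-oxobutanoate F3. Enol acetylation as in step 7 gives the E enol acetate F4, and diazo transfer as in step 8 gives the diazo ester F5. Decomposition of F5 by achiral Rh2(O2CC7H15)4 in the presence of 9 (hexanes, then 80 °C) should give, through the cyclopropane F6, the pantolactonyl ester F7, the lactone carbonyl shielding one face of the carbenoid. Reduction with i-Bu2AlH removes auxiliary and acetate together and gives 15. The sense of induction of the auxiliary is not established here, so the enantiomeric auxiliary is taken if it proves opposite.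

Step 14. Once the C4 hydroxyl is free next to the C6 ketone, retro-aldol opening of the five-membered ring or dehydration can set in. Protonation at C5 may also occur from the α face, and the C8=C9 alkene may drift into conjugation. The fallback keeps C4 silylated and replaces directed reduction by inversion; it sets out from 21 and ends at 26. Buffered fluoride (n-Bu4NF, AcOH, THF, −20 °C) cleaves only the enol ether and 22 is isolated. Reduction with NaBH4 and CeCl3·7H2O (MeOH, −40 °C), expected from the more open β face, gives the 6-epi alcohol F8. Mitsunobu esterification with veratric acid (PPh3, DIAD, toluene) inverts C6 and gives the 4-O-triethylsilyl ether of the target F9. HF·pyridine then removes the silyl group to give 26.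

Step 13. Acylation of the neopentylic C10 alcohol may be slow, and the activated angeloyl unit may meanwhile isomerise to the tigloyl isomer. The fallback builds the Z alkene on the ester instead of transferring it; it sets out from 18 and returns at 21. 18 is acylated with 2-[bis(2,2,2-trifluoroethoxy)phosphoryl]propanoic acid (from its ethyl ester by LiOH hydrolysis; dicyclohexylcarbodiimide, CH2Cl2) to the phosphonopropionate F10. Still–Gennari olefination of F10 with acetaldehyde (KN(SiMe3)2, 18-crown-6, THF, −78 °C) should give the Z-configured 2-methylbut-2-enoate 21.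

Further compounds
F1 | step 9 | (S)-pantolactonyl pent-4-enoate | C=CCCC(=O)O[C@@H]1C(=O)OCC1(C)C
F2 | step 9 | ozonide of F1 (diastereomer mixture) | O=C(CCC1OCOO1)O[C@@H]2C(=O)OCC2(C)C
F3 | step 9 | (S)-pantolactonyl 4-oxobutanoate | O=CCCC(=O)O[C@@H]1C(=O)OCC1(C)C
F4 | step 9 | (S)-pantolactonyl (E)-4-acetoxybut-3-enoate | CC(=O)O/C=C/CC(=O)O[C@@H]1C(=O)OCC1(C)C
F5 | step 9 | (S)-pantolactonyl (E)-4-acetoxy-2-diazobut-3-enoate | CC(=O)O/C=C/C(=[N+]=[N-])C(=O)O[C@@H]1C(=O)OCC1(C)C
F6 | step 9 | cis-divinylcyclopropane, pantolactonyl ester analogue of 13 | CC(=O)O/C=C/[C@@]1(C(=O)O[C@@H]3C(=O)OCC3(C)C)C[C@@]1(O[Si](C)(C)C(C)(C)C)C2=C(C)CC[C@@]2(O[Si](CC)(CC)CC)C(C)C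
F7 | step 9 | bicyclic cycloheptadiene, pantolactonyl ester analogue of 14 | CC(=O)O[C@@H]1C=C(C(=O)O[C@@H]3C(=O)OCC3(C)C)CC(O[Si](C)(C)C(C)(C)C)=C2[C@]1(C)CC[C@@]2(O[Si](CC)(CC)CC)C(C)C
F8 | step 14 | 6-epi alcohol (6R) with 4α-OSiEt3 and 10β-angelate | C/C=C(/C)C(=O)O[C@@H]1C=C(C)C[C@@H](O)[C@@H]2[C@]1(C)CC[C@@]2(O[Si](CC)(CC)CC)C(C)C
F9 | step 14 | 4-O-triethylsilyl ether of the target | C/C=C(/C)C(=O)O[C@@H]1C=C(C)C[C@H](OC(=O)c2ccc(OC)c(OC)c2)[C@@H]2[C@]1(C)CC[C@@]2(O[Si](CC)(CC)CC)C(C)C
F10 | step 13 | 2-[bis(2,2,2-trifluoroethoxy)phosphoryl]propanoate of 18 (epimers at the phosphonate carbon) | CC(C(=O)O[C@@H]1C=C(C)CC(O[Si](C)(C)C(C)(C)C)=C2[C@]1(C)CC[C@@]2(O[Si](CC)(CC)CC)C(C)C)P(=O)(OCC(F)(F)F)OCC(F)(F)F
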